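**Assumption:** the target has no stereocentres, so it is achiral and no enantioselective step is needed. The only stereo-element in the route is the E-alkene of chalcone 6, which is destroyed in Step 5.

## Retrosynthetic overview
1. The 8-OAc is installed last, by acetylating a free 8-OH. All other phenols are masked as benzyl ethers, which are removed by hydrogenolysis in the final step and leave the acetate intact.
2. The flavonol (pyranone) ring and its 3-OH come from an Algar–Flynn–Oyamada (AFO) oxidative cyclisation of a 2'-hydroxychalcone. The chalcone comes from a Claisen–Schmidt condensation of an acetophenone with 4-benzyloxybenzaldehyde.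
3. The C8 oxygen is introduced on the symmetric precursor 2',6'-dihydroxy-4'-methoxyacetophenone. After mono-benzylation, IBX ortho-hydroxylation can only reach C3, which is the only free carbon ortho to the remaining phenol. This is the proposed new step.
4. Ring order: the A-ring is fully functionalised first, then the B-ring is attached (chalcone), then the C-ring is closed (AFO).

## Route

**Step 1**
Reactants: 1 (2',6'-dihydroxy-4'-methoxyacetophenone)
Product: 2 (1-(2-benzyloxy-6-hydroxy-4-methoxyphenyl)ethanone)
Conditions: BnBr (1.0 equiv), K2CO3 (1.0 equiv), acetone, reflux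
Reagents that add atoms: benzyl bromide, BrCc1ccccc1
Why: Williamson mono-O-benzylation of the symmetric diol; the two OH groups are equivalent, so no regiochemical issue arises, and the statistical bis-ether is separated and recycled.

**Step 2**
Reactants: 2
Product: 3 (1-(6-benzyloxy-2,3-dihydroxy-4-methoxyphenyl)ethanone)
Conditions: (i) IBX (1.2 equiv), DMF, rt; (ii) aqueous Na2S2O4, rt (in situ reduction of the o-quinone)
Reagents that add atoms: IBX (supplies the new O atom), OI1(=O)OC(=O)c2ccccc12
Why: Proposed new method: IBX ortho-hydroxylation (Pettus-type) is extended to an H-bonded o-acylphenol. The phenol O–I(V) bond delivers oxygen to the adjacent carbon, giving an o-quinone that is reduced in situ. The closest known reaction is IBX oxidation of simple phenols to o-quinones followed by reduction. Here the only free ortho carbon is C3, which is activated by the ortho 4-OMe and the para 6-OBn and is meta to the acyl group. DMF breaks the OH···O=C chelate so the phenol can bind iodine. Ortho-directed delivery avoids the C5 (para) product that an Elbs-type oxidation would give.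

**Step 3**
Reactants: 3
Product: 4 (1-(3-allyloxy-6-benzyloxy-2-hydroxy-4-methoxyphenyl)ethanone)
Conditions: allyl bromide (1.05 equiv), K2CO3 (1.1 equiv), acetone, 25→50 °C
Reagents that add atoms: allyl bromide, C=CCBr
Why: Williamson etherification; the 2-OH is chelated to the ketone, so the 3-OH is the only free non-chelated phenol and is alkylated selectively. The allyl group can be removed later without touching the benzyl groups.

**Step 4**
Reactants: 4; 5 (4-benzyloxybenzaldehyde)
Product: 6 ((E)-chalcone: 1-(3-allyloxy-6-benzyloxy-2-hydroxy-4-methoxyphenyl)-3-(4-benzyloxyphenyl)prop-2-en-1-one)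
Conditions: KOH (aq. 50%), EtOH, rt, 2–3 d
Reagents that add atoms: none beyond aldehyde 5
Why: Claisen–Schmidt aldol condensation; dehydration gives the thermodynamic E-enone.

**Step 5**
Reactants: 6
Product: 7 (8-allyloxy-5,4'-bis(benzyloxy)-3-hydroxy-7-methoxyflavone)
Conditions: 30% H2O2, NaOH (aq.), MeOH/THF, 0 °C→rt
Reagents that add atoms: hydrogen peroxide, OO
Why: Algar–Flynn–Oyamada reaction: Weitz–Scheffer epoxidation of the enone, phenoxide 6-endo opening, then oxidation of the dihydroflavonol to the flavonol. This forms the pyranone ring and the 3-OH, and the aryl allyl and benzyl ethers are stable.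

**Step 6**
Reactants: 7
Product: 8 (8-allyloxy-3,5,4'-tris(benzyloxy)-7-methoxyflavone)
Conditions: BnBr (1.2 equiv), K2CO3, DMF, rt
Reagents that add atoms: benzyl bromide, BrCc1ccccc1
Why: Williamson benzylation of the acidic 3-OH so that only the 8-O is free after the next step.

**Step 7**
Reactants: 8
Product: 9 (3,5,4'-tris(benzyloxy)-8-hydroxy-7-methoxyflavone)
Conditions: Pd(PPh3)4 (5 mol%), K2CO3, MeOH, rt
Reagents that add atoms: none (the allyl group leaves as allyl methyl ether)
Why: Pd(0) π-allyl deallylation of an aryl allyl ether; the benzyl ethers, the enone and the methyl ether are untouched.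

**Step 8**
Reactants: 9
Product: 10 (8-acetoxy-3,5,4'-tris(benzyloxy)-7-methoxyflavone)
Conditions: Ac2O, pyridine, DMAP (cat.), CH2Cl2, 0 °C→rt
Reagents that add atoms: acetic anhydride, CC(=O)OC(C)=O
Why: Standard O-acylation of the only free phenol.

**Step 9**
Reactants: 10
Product: 11 (pollenitin 8-acetate)
Conditions: H2 (1 atm), 10% Pd/C, EtOAc/THF, rt, short reaction time
Reagents that add atoms: none (H2 only)
Why: Hydrogenolysis of the three benzyl ethers. Aryl acetate, methyl ether and the C2=C3/C4=O system survive, and the 5-OH is restored in its chelated form.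

## Compound list
1 | 2',6'-dihydroxy-4'-methoxyacetophenone | COc1cc(O)c(C(C)=O)c(O)c1 | starting material
2 | 1-(2-benzyloxy-6-hydroxy-4-methoxyphenyl)ethanone | COc1cc(O)c(C(C)=O)c(OCc2ccccc2)c1 | intermediate
3 | 1-(6-benzyloxy-2,3-dihydroxy-4-methoxyphenyl)ethanone | COc1cc(OCc2ccccc2)c(C(C)=O)c(O)c1O | intermediate
4 | 1-(3-allyloxy-6-benzyloxy-2-hydroxy-4-methoxyphenyl)ethanone | C=CCOc1c(OC)cc(OCc2ccccc2)c(C(C)=O)c1O | intermediate
5 | 4-benzyloxybenzaldehyde | O=Cc1ccc(OCc2ccccc2)cc1 | starting material
6 | (E)-chalcone, 2'-OH, 3'-OAllyl, 4'-OMe, 6'-OBn, 4-OBn | C=CCOc1c(OC)cc(OCc2ccccc2)c(C(=O)/C=C/c2ccc(OCc3ccccc3)cc2)c1O | intermediate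
7 | 8-allyloxy-5,4'-bis(benzyloxy)-3-hydroxy-7-methoxyflavone | C=CCOc1c(OC)cc(OCc2ccccc2)c2c(=O)c(O)c(-c3ccc(OCc4ccccc4)cc3)oc12 | intermediate
8 | 8-allyloxy-3,5,4'-tris(benzyloxy)-7-methoxyflavone | C=CCOc1c(OC)cc(OCc2ccccc2)c2c(=O)c(OCc3ccccc3)c(-c3ccc(OCc4ccccc4)cc3)oc12 | intermediate
9 | 3,5,4'-tris(benzyloxy)-8-hydroxy-7-methoxyflavone | COc1cc(OCc2ccccc2)c2c(=O)c(OCc3ccccc3)c(-c3ccc(OCc4ccccc4)cc3)oc2c1O | intermediate
10 | 8-acetoxy-3,5,4'-tris(benzyloxy)-7-methoxyflavone | COc1cc(OCc2ccccc2)c2c(=O)c(OCc3ccccc3)c(-c3ccc(OCc4ccccc4)cc3)oc2c1OC(C)=O | intermediate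
11 | pollenitin 8-acetate | COc1cc(O)c2c(=O)c(O)c(-c3ccc(O)cc3)oc2c1OC(C)=O | target

Simple reagents (BnBr, allyl bromide, IBX, H2O2, Ac2O) are identified by name and SMILES in the step fields and are not numbered.

**Total steps:** 9. **Longest linear sequence:** 9 steps (1→2→3→4→6→7→8→9→10→11, counting each conversion).

## Three steps most likely to fail
1. **Step 2 (proposed new IBX ortho-hydroxylation).** The chelated, acyl-bearing phenol may react sluggishly, or the o-quinone may be over-oxidised or lost.
   Fallback (known chemistry, different approach): Duff formylation of 2 (HMTA, TFA) at C3, ortho to the free OH, followed by Dakin oxidation (H2O2, NaOH) to give catechol 3.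
2. **Step 5 (AFO).** Yields can be modest, and aurone formation competes with the 6'-OBn chalcone.
   Fallback: cyclise 6 to the flavanone (NaOAc, EtOH, reflux). Make the TMS enol ether (LiHMDS, TMSCl) and oxidise it by Rubottom oxidation (DMDO) to the 3-hydroxyflavanone. Then dehydrogenate with I2/DMSO to give 7.
3. **Step 9 (hydrogenolysis in the presence of the acetate and flavonol).** Over-reduction of the flavonol, or acetyl loss or migration, is possible.
   Fallback: replace hydrogenolysis with Lewis-acid debenzylation, BCl3 with pentamethylbenzene as cation scavenger, CH2Cl2, –78 °C.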